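**Retrosynthetic overview**
- The three ester C–O bonds are each made by a Mitsunobu esterification with 6-epi-incarvilline (inversion at C6), one per step: the C1 ester and the side-chain ester are installed on the two alkene partners, and the C3 ester is formed last.
- The cyclobutane and its four stereocentres come from a head-to-tail [2+2] union of the incarvillinyl (E)-α-methylferulate with an (E)-enoyl oxazolidinone; hydroperoxide then frees the C3 acid.
- The enoyl imide comes from cross-metathesis of 3-acryloyloxazolidinone with the incarvillinyl (E)-3-methylhepta-2,6-dienoate (syn-carbocupration of the but-2-ynoate ester); the ferulic acid comes from vanillin by Doebner condensation.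
- 6-epi-Incarvilline comes from a keto carbamate by hydride reduction (N-methyl and C6 alcohol), after hydrogenation of the enone from a Pauson–Khand reaction that closes the piperidine and cyclopentenone rings together; the enyne comes from (R)-Roche ester and crotylamine by C–N amide formation.
- Ring order: piperidine and cyclopentenone (Pauson–Khand), then cyclobutane, then the last ester.

Assumption: the SMILES is taken literally, so the cyclobutane is (1S,2R,3S,4S) (C1 = methyl-bearing carbon, C2 = aryl-bearing carbon, C3 = the ring carbon bearing the other ring ester, C4 = side-chain carbon) and each amino alcohol unit is (4R,4aS,6R,7S,7aR).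
Abbreviation: Inc = the (4R,4aS,6R,7S,7aR)-2,4,7-trimethyloctahydro-1H-cyclopenta[c]pyridin-6-yl group. Compounds carrying Inc are named as free bases; where a step is run on an ammonium salt, the Conditions line says so.

**Route**

Step 1
Reactants: 1 methyl (2R)-3-hydroxy-2-methylpropanoate; 2 (2E)-but-2-en-1-amine
Product: 3 (2R)-N-[(2E)-but-2-en-1-yl]-3-hydroxy-2-methylpropanamide
Conditions: 2 (3 equiv), 2-hydroxypyridine (0.2 equiv), neat, 75 °C, 36 h
Reagents that add atoms: none
Why: Aminolysis of a β-hydroxy methyl ester by an unhindered primary amine (amide C–N bond formation) under neutral conditions that leave the α-stereocentre untouched.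

Step 2
Reactants: 3 (2R)-N-[(2E)-but-2-en-1-yl]-3-hydroxy-2-methylpropanamide
Product: 4 (2S)-3-{[(2E)-but-2-en-1-yl]amino}-2-methylpropan-1-ol
Conditions: LiAlH4 (3 equiv), THF, reflux; Fieser work-up
Reagents that add atoms: none
Why: LiAlH4 reduction of the secondary amide to the amine without touching the stereocentre or the isolated alkene (the descriptor changes only because the CIP ranking changes).

Step 3
Reactants: 4 (2S)-3-{[(2E)-but-2-en-1-yl]amino}-2-methylpropan-1-ol
Product: 5 methyl N-[(2E)-but-2-en-1-yl]-N-[(2S)-3-hydroxy-2-methylpropyl]carbamate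
Conditions: ClCO2Me (1.05 equiv), NaHCO3, THF/H2O, 0 °C
Reagents that add atoms: methyl chloroformate, COC(=O)Cl
Why: Schotten–Baumann N-acylation, in which the secondary amine reacts far faster than the primary alcohol, giving a non-basic nitrogen for the cobalt step and the future N-methyl carbon.

Step 4
Reactants: 5 methyl N-[(2E)-but-2-en-1-yl]-N-[(2S)-3-hydroxy-2-methylpropyl]carbamate
Product: 6 methyl N-[(2E)-but-2-en-1-yl]-N-[(2S)-2-methyl-3-oxopropyl]carbamate
Conditions: Dess–Martin periodinane (1.2 equiv), CH2Cl2, 0 °C to rt; used at once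
Reagents that add atoms: none
Why: Dess–Martin oxidation of the primary alcohol under neutral conditions that do not epimerise the α-methyl aldehyde.

Step 5
Reactants: 6 methyl N-[(2E)-but-2-en-1-yl]-N-[(2S)-2-methyl-3-oxopropyl]carbamate
Product: 7 methyl N-[(2E)-but-2-en-1-yl]-N-[(2R)-2-methylbut-3-yn-1-yl]carbamate
Conditions: dimethyl (1-diazo-2-oxopropyl)phosphonate (1.3 equiv), K2CO3 (2 equiv), MeOH, 0 °C to rt
Reagents that add atoms: dimethyl (1-diazo-2-oxopropyl)phosphonate, CC(=O)C(=[N+]=[N-])P(=O)(OC)OC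
Why: Ohira–Bestmann (Seyferth–Gilbert) homologation of the aldehyde to the terminal alkyne with mild carbonate base, which is routinely tolerated by α-methyl aldehydes.

Step 6
Reactants: 7 methyl N-[(2E)-but-2-en-1-yl]-N-[(2R)-2-methylbut-3-yn-1-yl]carbamate
Product: 8 methyl (4R,7S,7aS)-4,7-dimethyl-6-oxo-1,3,4,6,7,7a-hexahydro-2H-cyclopenta[c]pyridine-2-carboxylate
Conditions: Co2(CO)8 (20 mol%), tetramethylthiourea (1.2 equiv), CO (1 atm), toluene, 70 °C
Reagents that add atoms: carbon monoxide, [C-]#[O+]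
Why: Intramolecular Pauson–Khand reaction of the 1,7-enyne forms both rings; C7a is set by 1,3-induction from C4 (chair-like cobaltacycle with the C4 methyl and the C7a–C7 bond both pseudo-equatorial, so H4 and H7a end cis), and C7 follows from stereospecific syn insertion of the (E)-alkene (methyl trans to C1).

Step 7
Reactants: 8 methyl (4R,7S,7aS)-4,7-dimethyl-6-oxo-1,3,4,6,7,7a-hexahydro-2H-cyclopenta[c]pyridine-2-carboxylate
Product: 9 methyl (4R,4aS,7S,7aR)-4,7-dimethyl-6-oxooctahydro-2H-cyclopenta[c]pyridine-2-carboxylate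
Conditions: H2 (1 atm), 10% Pd/C, EtOAc, rt
Reagents that add atoms: none
Why: Heterogeneous hydrogenation of the ring-fusion enone delivers hydrogen to C4a from the face of the angular H7a, giving the cis-fused ketone with H4, H4a and H7a all cis.

Step 8
Reactants: 9 methyl (4R,4aS,7S,7aR)-4,7-dimethyl-6-oxooctahydro-2H-cyclopenta[c]pyridine-2-carboxylate
Product: 10 (4R,4aS,6S,7S,7aR)-2,4,7-trimethyloctahydro-1H-cyclopenta[c]pyridin-6-ol (6-epi-incarvilline)
Conditions: LiAlH4 (4 equiv), THF, −20 °C, then reflux; Fieser work-up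
Reagents that add atoms: none
Why: LiAlH4 attacks the ketone from the convex face of the cis-fused bicycle (the face of H4a and H7a), giving the 6S alcohol with OH trans to the C7 methyl, and on heating reduces the methyl carbamate to the N-methyl group.

Step 9
Reactants: 11 4-hydroxy-3-methoxybenzaldehyde (vanillin); 12 2-methylpropanedioic acid (methylmalonic acid)
Product: 13 (2E)-3-(4-hydroxy-3-methoxyphenyl)-2-methylprop-2-enoic acid
Conditions: 12 (1.5 equiv), piperidine (0.2 equiv), pyridine, 80 °C
Reagents that add atoms: none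
Why: Knoevenagel–Doebner condensation, in which aldol addition is followed by decarboxylative dehydration to the (E)-α-methylcinnamic acid (aryl cis to methyl); the free phenol is tolerated and the temperature is kept at 80 °C to avoid a second decarboxylation.

Step 10
Reactants: 13 (2E)-3-(4-hydroxy-3-methoxyphenyl)-2-methylprop-2-enoic acid; 10 (4R,4aS,6S,7S,7aR)-2,4,7-trimethyloctahydro-1H-cyclopenta[c]pyridin-6-ol
Product: 14 Inc (2E)-3-(4-hydroxy-3-methoxyphenyl)-2-methylprop-2-enoate
Conditions: 13 (1.3 equiv), PPh3 (1.5 equiv), DIAD (1.5 equiv), THF, 0 °C to rt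
Reagents that add atoms: none
Why: Mitsunobu esterification, in which the carboxylate (pKa about 4.5, far more acidic than the phenol) displaces the oxyphosphonium of 10 by SN2 from the convex face with inversion (6S to 6R) while the tertiary amine is inert; this places the most hindered ester of the target on an unhindered acid.

Step 11
Reactants: 15 but-2-ynoic acid; 10 (4R,4aS,6S,7S,7aR)-2,4,7-trimethyloctahydro-1H-cyclopenta[c]pyridin-6-ol
Product: 16 Inc but-2-ynoate
Conditions: PPh3 (1.3 equiv), DIAD (1.3 equiv), THF, 0 °C, 15 min; then 10 and 15 (1.2 equiv), −20 °C to rt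
Reagents that add atoms: none
Why: Mitsunobu esterification with an acidic ynoic acid (pKa about 2.6), again with SN2 inversion at C6 (6S to 6R); the betaine is pre-formed so that no free phosphine meets the ynoate.

Step 12
Reactants: 16 Inc but-2-ynoate; 17 but-3-en-1-ylmagnesium bromide
Product: 19 Inc (2E)-3-methylhepta-2,6-dienoate, via alkenylcopper adduct 18 (not isolated)
Conditions: 17 (1.3 equiv), CuI (1.3 equiv), THF, −40 °C; then 16, −78 °C, 1 h; MeOH, −78 °C; aq NH3/NH4Cl wash
Reagents that add atoms: none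
Why: syn-Carbocupration of the ynoate at −78 °C followed by protonation with retention places the butenyl chain trans to the ester, i.e. the (E)-trisubstituted enoate; the tertiary amine and the secondary-alkyl ester are inert to the organocopper.

Step 13
Reactants: 19 Inc (2E)-3-methylhepta-2,6-dienoate; 20 3-(prop-2-enoyl)-1,3-oxazolidin-2-one
Product: 21 Inc (2E,6E)-3-methyl-8-oxo-8-(2-oxo-1,3-oxazolidin-3-yl)octa-2,6-dienoate
Conditions: TsOH·H2O (1.05 equiv, amine held as its tosylate), 20 (2 equiv), second-generation Grubbs catalyst (5 mol%), CH2Cl2, 40 °C; aq NaHCO3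
Reagents that add atoms: none
Why: Olefin cross-metathesis of the terminal alkene with the acryloyl imide is (E)-selective, the electron-poor trisubstituted enoate is inert to the catalyst, and protonation keeps the amine from binding ruthenium.

Step 14
Reactants: 14 Inc (2E)-3-(4-hydroxy-3-methoxyphenyl)-2-methylprop-2-enoate; 21 Inc (2E,6E)-3-methyl-8-oxo-8-(2-oxo-1,3-oxazolidin-3-yl)octa-2,6-dienoate
Product: 22 Inc (1S,2R,3S,4S)-2-(4-hydroxy-3-methoxyphenyl)-1-methyl-4-[(3E)-3-methyl-5-oxo-5-(Inc-oxy)pent-3-en-1-yl]-3-(2-oxo-1,3-oxazolidine-3-carbonyl)cyclobutane-1-carboxylate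
Conditions: TfOH (1.0 equiv per amine, both partners as triflate salts), Sc(OTf)3 (10 mol%), 2,6-bis[(4S)-4-tert-butyl-4,5-dihydro-1,3-oxazol-2-yl]pyridine ((S,S)-t-Bu-pybox, 12 mol%), 14 (1.5 equiv), 4 Å MS, CH2Cl2, −40 °C, 450 nm LEDs; aq NaHCO3
Reagents that add atoms: none
Why: Proposed new method: a chiral-Lewis-acid-templated charge-transfer [2+2] photocycloaddition, in which two-point binding of imide 21 to the scandium–pybox complex makes its enoyl unit a strong acceptor that stacks in the ground state with the electron-rich guaiacyl alkene 14 (arene over the chelated imide, so the aryl-bearing carbon of 14 lies over the α-carbon of 21, head-to-tail); 450 nm light, absorbed only by this donor–acceptor pair, gives a contact radical-ion pair that couples at the ferulate α-carbon and the enoyl β-carbon (the spin-bearing positions, as in lignan 8-coupling and radical conjugate addition) and then closes by C-alkylation of the scandium enolate by the quinone-methide-type cation before bond rotation, so both alkene geometries are kept (aryl cis to methyl, acyl trans to the side chain), the aryl ends cis to the acyl group, and addition to the ligand-exposed Cα-Re/Cβ-Si face of 21 sets all four stereocentres as 1S,2R,3S,4S, while the non-chelating trisubstituted enoate is untouched and the two amines, held as ammonium triflates, can neither bind scandium nor act as competing electron donors; the closest known chemistry is the chiral-Lewis-acid-catalysed [2+2] photocycloaddition of enones and the Lewis-acid-catalysed polar [2+2] cycloaddition of electron-rich styrenes with chelating acceptors, neither shown for the head-to-tail union of two conjugated acyl alkenes.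

Step 15
Reactants: 22 Inc (1S,2R,3S,4S)-2-(4-hydroxy-3-methoxyphenyl)-1-methyl-4-[(3E)-3-methyl-5-oxo-5-(Inc-oxy)pent-3-en-1-yl]-3-(2-oxo-1,3-oxazolidine-3-carbonyl)cyclobutane-1-carboxylate
Product: 24 (1S,2R,3S,4S)-1-[(Inc-oxy)carbonyl]-2-(4-hydroxy-3-methoxyphenyl)-1-methyl-4-[(3E)-3-methyl-5-oxo-5-(Inc-oxy)pent-3-en-1-yl]cyclobutane-3-carboxylic acid (locants as in 22), via peroxy acid 23 (not isolated)
Conditions: LiOH·H2O (2.5 equiv), 30% H2O2 (4 equiv), THF/H2O (3:1), 0 °C, 1 h; Na2SO3; 1 M HCl to pH 7; extraction with CHCl3/i-PrOH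
Reagents that add atoms: hydrogen peroxide, OO
Why: Evans-type hydroperoxide cleavage, in which the α-effect nucleophile attacks the exocyclic imide carbonyl at 0 °C far faster than the two hindered secondary-alkyl esters or the β,β-disubstituted enoate, turning the only epimerisable centre (C3) into a carboxylate, and sulfite reduces the percarboxylate to the acid.

Step 16
Reactants: 24 (1S,2R,3S,4S)-1-[(Inc-oxy)carbonyl]-2-(4-hydroxy-3-methoxyphenyl)-1-methyl-4-[(3E)-3-methyl-5-oxo-5-(Inc-oxy)pent-3-en-1-yl]cyclobutane-3-carboxylic acid; 10 (4R,4aS,6S,7S,7aR)-2,4,7-trimethyloctahydro-1H-cyclopenta[c]pyridin-6-ol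
Product: 25 tri-Inc ester of (1S,2R,3S,4S)-4-[(3E)-4-carboxy-3-methylbut-3-en-1-yl]-2-(4-hydroxy-3-methoxyphenyl)-1-methylcyclobutane-1,3-dicarboxylic acid (target CNP0251577.3)
Conditions: 10 (1.5 equiv), PPh3 (2 equiv), DIAD (2 equiv), THF, 0 °C to rt
Reagents that add atoms: none
Why: Mitsunobu esterification forms the last ester C–O bond by SN2 of the C3 carboxylate on the oxyphosphonium of 10 with inversion (6S to 6R); the acid is never activated, so C3 cannot epimerise, and the carboxylic acid reacts in preference to the phenol.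

**Compound list**
1 | methyl (2R)-3-hydroxy-2-methylpropanoate | COC(=O)[C@H](C)CO | starting material
2 | (2E)-but-2-en-1-amine | C/C=C/CN | starting material
3 | (2R)-N-[(2E)-but-2-en-1-yl]-3-hydroxy-2-methylpropanamide | C/C=C/CNC(=O)[C@H](C)CO | intermediate
4 | (2S)-3-{[(2E)-but-2-en-1-yl]amino}-2-methylpropan-1-ol | C/C=C/CNC[C@H](C)CO | intermediate
5 | methyl N-[(2E)-but-2-en-1-yl]-N-[(2S)-3-hydroxy-2-methylpropyl]carbamate | C/C=C/CN(C(=O)OC)C[C@H](C)CO | intermediate
6 | methyl N-[(2E)-but-2-en-1-yl]-N-[(2S)-2-methyl-3-oxopropyl]carbamate | C/C=C/CN(C(=O)OC)C[C@H](C)C=O | intermediate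
7 | methyl N-[(2E)-but-2-en-1-yl]-N-[(2R)-2-methylbut-3-yn-1-yl]carbamate | C/C=C/CN(C(=O)OC)C[C@H](C)C#C | intermediate
8 | methyl (4R,7S,7aS)-4,7-dimethyl-6-oxo-1,3,4,6,7,7a-hexahydro-2H-cyclopenta[c]pyridine-2-carboxylate | O=C1C=C2[C@@H](CN(C(=O)OC)C[C@@H]2C)[C@@H]1C | intermediate
9 | methyl (4R,4aS,7S,7aR)-4,7-dimethyl-6-oxooctahydro-2H-cyclopenta[c]pyridine-2-carboxylate | O=C1C[C@@H]2[C@@H](CN(C(=O)OC)C[C@@H]2C)[C@@H]1C | intermediate
10 | (4R,4aS,6S,7S,7aR)-2,4,7-trimethyloctahydro-1H-cyclopenta[c]pyridin-6-ol (6-epi-incarvilline) | O[C@H]1C[C@@H]2[C@@H](CN(C)C[C@@H]2C)[C@@H]1C | intermediate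
11 | 4-hydroxy-3-methoxybenzaldehyde (vanillin) | COc1cc(C=O)ccc1O | starting material
12 | 2-methylpropanedioic acid (methylmalonic acid) | CC(C(=O)O)C(=O)O | starting material
13 | (2E)-3-(4-hydroxy-3-methoxyphenyl)-2-methylprop-2-enoic acid | COc1cc(/C=C(\C)C(=O)O)ccc1O | intermediate
14 | Inc (2E)-3-(4-hydroxy-3-methoxyphenyl)-2-methylprop-2-enoate | COc1cc(/C=C(\C)C(=O)O[C@@H]2C[C@@H]3[C@@H](CN(C)C[C@@H]3C)[C@@H]2C)ccc1O | intermediate
15 | but-2-ynoic acid | CC#CC(=O)O | starting material
16 | Inc but-2-ynoate | CC#CC(=O)O[C@@H]1C[C@@H]2[C@@H](CN(C)C[C@@H]2C)[C@@H]1C | intermediate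
17 | but-3-en-1-ylmagnesium bromide | C=CCC[Mg]Br | starting material
18 | alkenylcopper adduct, Inc (2Z)-2-cuprio-3-methylhepta-2,6-dienoate | C=CCC/C(C)=C(\[Cu])C(=O)O[C@@H]1C[C@@H]2[C@@H](CN(C)C[C@@H]2C)[C@@H]1C | intermediate
19 | Inc (2E)-3-methylhepta-2,6-dienoate | C=CCC/C(C)=C/C(=O)O[C@@H]1C[C@@H]2[C@@H](CN(C)C[C@@H]2C)[C@@H]1C | intermediate
20 | 3-(prop-2-enoyl)-1,3-oxazolidin-2-one | C=CC(=O)N1CCOC1=O | starting material
21 | Inc (2E,6E)-3-methyl-8-oxo-8-(2-oxo-1,3-oxazolidin-3-yl)octa-2,6-dienoate | O=C(/C=C/CC/C(C)=C/C(=O)O[C@@H]1C[C@@H]2[C@@H](CN(C)C[C@@H]2C)[C@@H]1C)N1CCOC1=O | intermediate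
22 | Inc (1S,2R,3S,4S)-2-(4-hydroxy-3-methoxyphenyl)-1-methyl-4-[(3E)-3-methyl-5-oxo-5-(Inc-oxy)pent-3-en-1-yl]-3-(2-oxo-1,3-oxazolidine-3-carbonyl)cyclobutane-1-carboxylate | COc1cc([C@H]2[C@@H](C(=O)N3CCOC3=O)[C@H](CC/C(C)=C/C(=O)O[C@@H]3C[C@@H]4[C@@H](CN(C)C[C@@H]4C)[C@@H]3C)[C@]2(C)C(=O)O[C@@H]2C[C@@H]3[C@@H](CN(C)C[C@@H]3C)[C@@H]2C)ccc1O | intermediate
23 | peroxy acid, (1S,2R,3S,4S)-1-[(Inc-oxy)carbonyl]-2-(4-hydroxy-3-methoxyphenyl)-1-methyl-4-[(3E)-3-methyl-5-oxo-5-(Inc-oxy)pent-3-en-1-yl]cyclobutane-3-carboperoxoic acid (locants as in 22) | COc1cc([C@H]2[C@@H](C(=O)OO)[C@H](CC/C(C)=C/C(=O)O[C@@H]3C[C@@H]4[C@@H](CN(C)C[C@@H]4C)[C@@H]3C)[C@]2(C)C(=O)O[C@@H]2C[C@@H]3[C@@H](CN(C)C[C@@H]3C)[C@@H]2C)ccc1O | intermediate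
24 | (1S,2R,3S,4S)-1-[(Inc-oxy)carbonyl]-2-(4-hydroxy-3-methoxyphenyl)-1-methyl-4-[(3E)-3-methyl-5-oxo-5-(Inc-oxy)pent-3-en-1-yl]cyclobutane-3-carboxylic acid (locants as in 22) | COc1cc([C@H]2[C@@H](C(=O)O)[C@H](CC/C(C)=C/C(=O)O[C@@H]3C[C@@H]4[C@@H](CN(C)C[C@@H]4C)[C@@H]3C)[C@]2(C)C(=O)O[C@@H]2C[C@@H]3[C@@H](CN(C)C[C@@H]3C)[C@@H]2C)ccc1O | intermediate
25 | tri-Inc ester of (1S,2R,3S,4S)-4-[(3E)-4-carboxy-3-methylbut-3-en-1-yl]-2-(4-hydroxy-3-methoxyphenyl)-1-methylcyclobutane-1,3-dicarboxylic acid (CNP0251577.3) | COc1cc([C@H]2[C@@H](C(=O)O[C@@H]3C[C@@H]4[C@@H](CN(C)C[C@@H]4C)[C@@H]3C)[C@H](CC/C(C)=C/C(=O)O[C@@H]3C[C@@H]4[C@@H](CN(C)C[C@@H]4C)[C@@H]3C)[C@]2(C)C(=O)O[C@@H]2C[C@@H]3[C@@H](CN(C)C[C@@H]3C)[C@@H]2C)ccc1O | target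

**Step count and risks**
Total steps: 16. Longest linear sequence: 14 (steps 1–8, then steps 11–16); the ferulate branch is steps 9–10 and joins at step 14.

The three steps most likely to fail:

Step 14 (the proposed new cycloaddition). The donor–acceptor pair may associate too weakly or return the electron without bonding. The phenol ring may add to the activated imide in a Friedel–Crafts sense, and the ion pair may close through oxygen. The sense of face selection is a design expectation, not a precedent; the mirror-image ligand would be used if it proved opposite. The fallback uses known chemistry and sets out from 14 and 21, both as triflate salts: uncatalysed, thioxanthone-sensitised crossed [2+2] photocycloaddition (405 nm, MeCN), the long-established way of adding cinnamates to alkenes. This is unselective and low-yielding and gives regio- and stereoisomers. Because both partners carry the same enantiopure ester group, the head-to-tail adduct forms as 22 together with its cyclobutane diastereomer Inc (1R,2S,3R,4R)-2-(4-hydroxy-3-methoxyphenyl)-1-methyl-4-[(3E)-3-methyl-5-oxo-5-(Inc-oxy)pent-3-en-1-yl]-3-(2-oxo-1,3-oxazolidine-3-carbonyl)cyclobutane-1-carboxylate F1. Preparative HPLC separates the two, and the route is rejoined at 22.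

Step 15 (hydroperoxide cleavage). Hydrogen peroxide or the percarboxylate may oxidise the two tertiary amines to N-oxides, the esters may be partly hydrolysed, and the zwitterionic product is awkward to isolate. The fallback avoids any oxidant and sets out from 22: LiSEt (from EtSH and n-BuLi, 3 equiv) in THF at 0 °C cleaves the imide exocyclically to the thioester Inc (1S,2R,3S,4S)-3-[(ethylsulfanyl)carbonyl]-2-(4-hydroxy-3-methoxyphenyl)-1-methyl-4-[(3E)-3-methyl-5-oxo-5-(Inc-oxy)pent-3-en-1-yl]cyclobutane-1-carboxylate F2. Silver-assisted hydrolysis (AgNO3, 2,6-lutidine, THF/H2O, rt), which is specific for the thioester, then returns to the route at 24.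

Step 6 (Pauson–Khand). A 1,7-enyne with an internal alkene is a slow substrate, and the 1,3-induction may be only moderate. The minor 7a-epimer would have to be removed by chromatography, since base equilibration would risk racemisation.

**Further compounds**
F1 | step 14 | Inc (1R,2S,3R,4R)-2-(4-hydroxy-3-methoxyphenyl)-1-methyl-4-[(3E)-3-methyl-5-oxo-5-(Inc-oxy)pent-3-en-1-yl]-3-(2-oxo-1,3-oxazolidine-3-carbonyl)cyclobutane-1-carboxylate | COc1cc([C@@H]2[C@H](C(=O)N3CCOC3=O)[C@@H](CC/C(C)=C/C(=O)O[C@@H]3C[C@@H]4[C@@H](CN(C)C[C@@H]4C)[C@@H]3C)[C@@]2(C)C(=O)O[C@@H]2C[C@@H]3[C@@H](CN(C)C[C@@H]3C)[C@@H]2C)ccc1O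
F2 | step 15 | Inc (1S,2R,3S,4S)-3-[(ethylsulfanyl)carbonyl]-2-(4-hydroxy-3-methoxyphenyl)-1-methyl-4-[(3E)-3-methyl-5-oxo-5-(Inc-oxy)pent-3-en-1-yl]cyclobutane-1-carboxylate | COc1cc([C@H]2[C@@H](C(=O)SCC)[C@H](CC/C(C)=C/C(=O)O[C@@H]3C[C@@H]4[C@@H](CN(C)C[C@@H]4C)[C@@H]3C)[C@]2(C)C(=O)O[C@@H]2C[C@@H]3[C@@H](CN(C)C[C@@H]3C)[C@@H]2C)ccc1O
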